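**Plan**

- Retrosynthesis: the C3–Br bond of ring A is cut first (back to a C3 carboxylic acid), then C3–C3a of ring A (the pyrrole ring opens to an N-aryl enamino ester), then the enamine N–C bond (aniline plus methyl propiolate), then C5–Br and C3'–Br, and last the N1'–C4 bond joining ring B to the benzene ring of ring A.
- Forward: ring B is bought as 5-bromoindole and N-arylated with 4-iodo-2-nitroanisole. C3' is brominated, the nitro group is reduced and C5 is brominated para to the amine. Propiolate addition and anodic closure build the pyrrole ring of ring A, and the C3 ester is exchanged for bromine at the end.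
- Enabling feature: in the anilino ring, C7 carries OMe, C4 carries N1' of ring B and C5 carries Br. C3a is therefore the only free carbon ortho to nitrogen, so C3–C3a closure can give one indole only. C3' of ring B is already blocked by bromine.
- Stereochemistry: the target has no stereocentre. The Z enamine double bond, set by the N–H···O=C hydrogen bond, disappears on aromatisation.

Key step: step 6

Assumption: enamino ester 8 is drawn as its hydrogen-bonded Z isomer; any E isomer would be carried forward with it, since the geometry is lost on ring closure.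

**Route**

Step 1
Reactants: 1 5-bromo-1H-indole; 2 4-iodo-1-methoxy-2-nitrobenzene
Product: 3 5-bromo-1-(4-methoxy-3-nitrophenyl)-1H-indole
Conditions: CuI (10 mol%), trans-N,N'-dimethylcyclohexane-1,2-diamine (20 mol%), K3PO4, toluene, 110 °C
Reagents that add atoms: none
Why: Ullmann–Goldberg N-arylation of an indole with monovalent copper and a diamine ligand, in which the unhindered C–I bond of 2 should react well before the C5–Br bond of 1, with the nitro and methoxy groups inert.

Step 2
Reactants: 3 5-bromo-1-(4-methoxy-3-nitrophenyl)-1H-indole
Product: 4 3,5-dibromo-1-(4-methoxy-3-nitrophenyl)-1H-indole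
Conditions: NBS (1.05 equiv), DMF, 0 °C
Reagents that add atoms: N-bromosuccinimide, O=C1CCC(=O)N1Br
Why: Electrophilic aromatic substitution at C3', the most nucleophilic carbon of the N-arylindole, while the nitroanisole ring is too deactivated to compete.

Step 3
Reactants: 4 3,5-dibromo-1-(4-methoxy-3-nitrophenyl)-1H-indole
Product: 5 5-(3,5-dibromo-1H-indol-1-yl)-2-methoxyaniline
Conditions: Fe powder, NH4Cl, EtOH/H2O (4:1), 80 °C
Reagents that add atoms: none
Why: Béchamp-type dissolving-metal reduction of the nitro group under near-neutral conditions, which should leave the aryl bromide and the 3-bromoindole intact where catalytic hydrogenation would not.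

Step 4
Reactants: 5 5-(3,5-dibromo-1H-indol-1-yl)-2-methoxyaniline
Product: 6 4-bromo-5-(3,5-dibromo-1H-indol-1-yl)-2-methoxyaniline
Conditions: NBS (1.0 equiv), DMF, −10 to 0 °C
Reagents that add atoms: N-bromosuccinimide, O=C1CCC(=O)N1Br
Why: Electrophilic aromatic bromination para to the free amino group, the strongest director, with one equivalent at low temperature sparing the ortho carbon needed later and ring B already deactivated by two bromines.

Step 5
Reactants: 6 4-bromo-5-(3,5-dibromo-1H-indol-1-yl)-2-methoxyaniline; 7 methyl propiolate
Product: 8 methyl (Z)-3-{[4-bromo-5-(3,5-dibromo-1H-indol-1-yl)-2-methoxyphenyl]amino}prop-2-enoate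
Conditions: 7 (1.5 equiv), MeOH, 50 °C
Reagents that add atoms: none
Why: Aza-Michael addition (hydroamination) of the aniline to the ynoate, the Z enamino ester being favoured by the N–H···O=C hydrogen bond and any E isomer able to equilibrate through the imine tautomer.

Step 6
Reactants: 8 methyl (Z)-3-{[4-bromo-5-(3,5-dibromo-1H-indol-1-yl)-2-methoxyphenyl]amino}prop-2-enoate
Product: 9 methyl 5-bromo-4-(3,5-dibromo-1H-indol-1-yl)-7-methoxy-1H-indole-3-carboxylate
Conditions: KI (0.5 equiv), DMF/H2O (9:1), undivided cell, graphite anode, Pt cathode, constant current (ca. 7 mA, ca. 2.5 F/mol), rt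
Reagents that add atoms: none
Why: Iodide is oxidised at the graphite anode to iodine, which iodinates the enamino ester at nitrogen or at its α-carbon; ionisation of the resulting α-iodo imine tautomer makes C3 electrophilic, C3a of the anilino ring attacks it, and loss of HI aromatises the new pyrrole while protons are reduced to H2 at the Pt cathode, so iodide is regenerated and the net change is loss of H2. The closest known reaction type is the iodide-mediated electrochemical dehydrogenative annulation of N-aryl enamino esters and enaminones to indoles. The pyrrole ring of ring A closes by formation of the C3–C3a bond, a five-membered Friedel–Crafts-type closure (5-exo-tet with respect to the departing iodide) onto an arene carbon ortho to nitrogen. No stereocentre is formed. Regioselectivity is secured by the substrate, because the other ortho carbon carries OMe (the future C7) and only the carbon between nitrogen and the N-indolyl-bearing carbon is free; chemoselectivity rests on the low potential of the iodide/iodine couple, which should leave ring B (C3' blocked by Br, ring deactivated by two bromines) and the anisole unit unoxidised, and on proton reduction at Pt outrunning cathodic C–Br cleavage.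

Step 7
Reactants: 9 methyl 5-bromo-4-(3,5-dibromo-1H-indol-1-yl)-7-methoxy-1H-indole-3-carboxylate
Product: 10 5-bromo-4-(3,5-dibromo-1H-indol-1-yl)-7-methoxy-1H-indole-3-carboxylic acid
Conditions: KOH, THF/MeOH/H2O, 65 °C; then aq. HCl to pH 3, 0 °C
Reagents that add atoms: potassium hydroxide, [K+].[OH-]
Why: Saponification of the methyl ester by acyl–oxygen cleavage with hydroxide, conditions under which aryl and heteroaryl bromides do not react, with cold acidification to avoid premature decarboxylation.

Step 8
Reactants: 10 5-bromo-4-(3,5-dibromo-1H-indol-1-yl)-7-methoxy-1H-indole-3-carboxylic acid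
Product: 11 rivularin B, 3,5-dibromo-4-(3,5-dibromo-1H-indol-1-yl)-7-methoxy-1H-indole
Conditions: NBS (1.0 equiv), DMF, 0 °C, dark
Reagents that add atoms: N-bromosuccinimide, O=C1CCC(=O)N1Br
Why: Decarboxylative ipso-bromination (halodecarboxylation) of an indole-3-carboxylic acid, in which electrophilic bromine adds at C3 and the 3H-indolium carboxylate loses CO2 to rearomatise, so bromine ends up only where the carboxyl group stood and the sensitive NH-free 3-bromoindole appears last.

**Compound list**

1 | 5-bromo-1H-indole | Brc1ccc2[nH]ccc2c1 | starting material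
2 | 4-iodo-1-methoxy-2-nitrobenzene (4-iodo-2-nitroanisole) | COc1ccc(I)cc1[N+](=O)[O-] | starting material
3 | 5-bromo-1-(4-methoxy-3-nitrophenyl)-1H-indole | COc1ccc(-n2ccc3cc(Br)ccc32)cc1[N+](=O)[O-] | intermediate
4 | 3,5-dibromo-1-(4-methoxy-3-nitrophenyl)-1H-indole | COc1ccc(-n2cc(Br)c3cc(Br)ccc32)cc1[N+](=O)[O-] | intermediate
5 | 5-(3,5-dibromo-1H-indol-1-yl)-2-methoxyaniline | COc1ccc(-n2cc(Br)c3cc(Br)ccc32)cc1N | intermediate
6 | 4-bromo-5-(3,5-dibromo-1H-indol-1-yl)-2-methoxyaniline | COc1cc(Br)c(-n2cc(Br)c3cc(Br)ccc32)cc1N | intermediate
7 | methyl propiolate | C#CC(=O)OC | starting material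
8 | methyl (Z)-3-{[4-bromo-5-(3,5-dibromo-1H-indol-1-yl)-2-methoxyphenyl]amino}prop-2-enoate | COC(=O)/C=C\Nc1cc(-n2cc(Br)c3cc(Br)ccc32)c(Br)cc1OC | intermediate
9 | methyl 5-bromo-4-(3,5-dibromo-1H-indol-1-yl)-7-methoxy-1H-indole-3-carboxylate | COC(=O)c1c[nH]c2c(OC)cc(Br)c(-n3cc(Br)c4cc(Br)ccc43)c12 | intermediate
10 | 5-bromo-4-(3,5-dibromo-1H-indol-1-yl)-7-methoxy-1H-indole-3-carboxylic acid | OC(=O)c1c[nH]c2c(OC)cc(Br)c(-n3cc(Br)c4cc(Br)ccc43)c12 | intermediate
11 | rivularin B, 3,5-dibromo-4-(3,5-dibromo-1H-indol-1-yl)-7-methoxy-1H-indole | COc1cc(Br)c(-n2cc(Br)c3cc(Br)ccc32)c2c(Br)c[nH]c12 | target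

**Count**

Total steps: 8. Longest linear sequence: 8 steps (from 1 or 2 to 11).

**Steps most likely to fail**

Step 6. The enamine of 8 has no substituent on the carbon next to nitrogen, so anodically formed iodine may be consumed by oligomerisation or over-oxidation of the enamine or the methoxyaniline ring. This could happen before the crowded ortho carbon, wedged between nitrogen and the N-indolyl-bearing carbon, attacks. The fallback sets out from aniline 6. Iodination with NIS (MeCN, 0 °C) at the only free carbon ortho to the amino group should give 4-bromo-3-(3,5-dibromo-1H-indol-1-yl)-2-iodo-6-methoxyaniline F1. Addition of F1 to methyl propiolate 7 (MeOH, 60 °C) should give methyl (Z)-3-{[4-bromo-3-(3,5-dibromo-1H-indol-1-yl)-2-iodo-6-methoxyphenyl]amino}prop-2-enoate F2. An intramolecular Heck-type cyclisation (Pd(OAc)2, PPh3, Et3N, DMF, 90 °C) then forms the same C3–C3a bond, zerovalent palladium inserting into the C–I bond well before any C–Br bond, and the sequence comes back to the route at ester 9.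

Step 1. Once the aryl iodide runs low, the copper catalyst may begin to engage the C5–Br bond of 1, giving N-arylated oligomers and stalled conversion. The fallback sets out from 2 and makes the C–N bond before any bromine is on the nitrogen partner. Buchwald–Hartwig amination of 2 with purchased indoline (Pd(OAc)2, rac-BINAP, Cs2CO3, toluene, 100 °C) should give 1-(4-methoxy-3-nitrophenyl)-2,3-dihydro-1H-indole F3. NBS (DMF, 0 °C) then brominates para to the indoline nitrogen to give 5-bromo-1-(4-methoxy-3-nitrophenyl)-2,3-dihydro-1H-indole F4. Dehydrogenation with DDQ (toluene, rt) comes back to the route at 3.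

Step 8. Bromination at C2 or C6 of the electron-rich methoxyindole may compete with ipso attack at the crowded C3, and the NH-free 3-bromoindole may degrade during isolation. The fallback sets out from acid 10 and separates the two events. Protodecarboxylation (cat. K2CO3, DMF, 130 °C) should give 5-bromo-4-(3,5-dibromo-1H-indol-1-yl)-7-methoxy-1H-indole F5. Buffered C3 bromination with pyridinium tribromide in pyridine at 0 °C then comes back to the route at 11.

**Further compounds**

F1 | step 6 | 4-bromo-3-(3,5-dibromo-1H-indol-1-yl)-2-iodo-6-methoxyaniline | COc1cc(Br)c(-n2cc(Br)c3cc(Br)ccc32)c(I)c1N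
F2 | step 6 | methyl (Z)-3-{[4-bromo-3-(3,5-dibromo-1H-indol-1-yl)-2-iodo-6-methoxyphenyl]amino}prop-2-enoate | COC(=O)/C=C\Nc1c(I)c(-n2cc(Br)c3cc(Br)ccc32)c(Br)cc1OC
F3 | step 1 | 1-(4-methoxy-3-nitrophenyl)-2,3-dihydro-1H-indole | COc1ccc(N2CCc3ccccc32)cc1[N+](=O)[O-]
F4 | step 1 | 5-bromo-1-(4-methoxy-3-nitrophenyl)-2,3-dihydro-1H-indole | COc1ccc(N2CCc3cc(Br)ccc32)cc1[N+](=O)[O-]
F5 | step 8 | 5-bromo-4-(3,5-dibromo-1H-indol-1-yl)-7-methoxy-1H-indole | COc1cc(Br)c(-n2cc(Br)c3cc(Br)ccc32)c2cc[nH]c12
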